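**Retrosynthetic overview**
- The C7 acetate is installed last. Both Z-alkenes come from one semihydrogenation of a diyne diol.
- The C7–C8 bond and the C7/C8 stereocentres come from a dianion anti-aldol of a 2-chloro-4-hydroxy-4-octynylcyclopentenone with methyl 7-oxohept-5-ynoate.
- The C10–Cl bond comes from pyridine-mediated α-chlorination of the enone.
- The C12–C13 bond and the C12 carbinol stereocentre come from a chiral-biphenol-catalysed desymmetrising propargylboration of cyclopent-4-ene-1,3-dione with a 3-pentylallenylboronate (new reaction).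
- Ring order: the only ring, the cyclopentenone, is bought intact as the ene-dione; no ring is formed in the route.

Position labels: prostanoid numbering (C1 = ester carbon, C8–C12 = ring, C20 = chain end); the target is 7S, 8R, 12S, 5Z, 14Z.
The hand of 3,3'-Br2-BINOL is not assigned in advance; step 2 needs the one that gives Re-face attack and the (S)-carbinol.

**Step 1**
Reactants: 1 1-bromooct-2-yne
Product: 2 5,5-dimethyl-2-(octa-1,2-dien-3-yl)-1,3,2-dioxaborinane
Conditions: B2nep2 (1.1 equiv), CuCl (5 mol %), Xantphos (5 mol %), KOt-Bu (1.2 equiv), THF, 0 °C → rt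
Reagents that add atoms: bis(neopentyl glycolato)diboron (B2nep2), CC1(C)COB(OC1)B1OCC(C)(C)CO1
Why: The ligated Cu–B species adds syn across the alkyne with boron on the pentyl-bearing carbon and β-bromide elimination gives the allene (copper-catalysed SN2′ boryl substitution of a propargylic electrophile); no stereocentre is formed.

**Step 2**
Reactants: 2 5,5-dimethyl-2-(octa-1,2-dien-3-yl)-1,3,2-dioxaborinane; 3 cyclopent-4-ene-1,3-dione
Product: 5 (4S)-4-hydroxy-4-(oct-2-yn-1-yl)cyclopent-2-en-1-one, via borate ester 4 (not isolated)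
Conditions: 3,3'-Br2-BINOL (10 mol %, the antipode that furnishes the (S)-carbinol), t-BuOH (2 equiv), PhCH3/PhCF3 3:1, −20 °C → 0 °C; pH 7 buffer
Reagents that add atoms: none
Why: Proposed new method: the diol exchanges onto boron to give a more Lewis-acidic chiral mixed boronate whose free naphthol OH hydrogen-bonds the remaining B–O oxygen, one carbonyl of 3 (the two are homotopic, so only π-face selection is needed) binds boron, and the allene CH2 terminus is delivered through a closed six-membered SE2′ chair to the Re face, the flat CH=CH arm and the CH2C(=O) arm being told apart by the 3-bromo group, which sets C12 as S before t-BuOH releases 5 and turns the catalyst over; the closest known reaction type is the chiral-biphenol-catalysed allyl- and allenylboration of simple ketones, not yet shown for a cyclic ene-1,3-dione or for a 3-alkylallenylboronate.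

**Step 3**
Reactants: 5 (4S)-4-hydroxy-4-(oct-2-yn-1-yl)cyclopent-2-en-1-one
Product: 6 (4S)-2-chloro-4-hydroxy-4-(oct-2-yn-1-yl)cyclopent-2-en-1-one
Conditions: PhICl2 (1.2 equiv), pyridine (3 equiv), CH2Cl2, 0 °C, dark
Reagents that add atoms: (dichloroiodo)benzene, ClI(Cl)c1ccccc1
Why: Pyridine adds reversibly to the enone β-carbon, the resulting enolate is chlorinated at C2 and E1cB loss of pyridine restores the enone (amine-mediated α-halogenation of an enone, the chloro counterpart of the Johnson α-iodination), while the dialkyl alkyne, the tertiary alcohol and the C4 stereocentre are untouched.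

**Step 4**
Reactants: 7 3,3-diethoxyprop-1-yne; 8 4-bromo-1,1,1-trimethoxybutane
Product: 12 methyl 7-oxohept-5-ynoate, via lithium acetylide 9 (not isolated), via acetal orthoester 10 (not isolated), via acetal ester 11 (not isolated)
Conditions: n-BuLi, THF, −78 °C; 8, HMPA, −78 °C → rt; 0.1 M aq. HCl, THF, 0 °C; then 80% aq. HCO2H, rt
Reagents that add atoms: water, O
Why: SN2 alkylation of a lithium acetylide by a primary bromide, with the ester masked as a base-stable orthoester and the aldehyde as an acetal, is followed by staged acid hydrolysis (orthoester first, then the propargylic acetal); no stereocentre is formed.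

**Step 5**
Reactants: 6 (4S)-2-chloro-4-hydroxy-4-(oct-2-yn-1-yl)cyclopent-2-en-1-one; 12 methyl 7-oxohept-5-ynoate
Product: 15 methyl (7R)-7-[(1R,5S)-3-chloro-5-hydroxy-5-(oct-2-yn-1-yl)-2-oxocyclopent-3-en-1-yl]-7-hydroxyhept-5-ynoate, via dianion 13 (not isolated), via aldolate 14 (not isolated)
Conditions: LiN(SiMe3)2 (2.1 equiv), THF, −78 °C; 12 (1.3 equiv), −78 °C, 20 min; AcOH, −78 °C
Reagents that add atoms: none
Why: The alkoxide–dienolate dianion cannot β-eliminate, and its ring-locked E-enolate reacts through a closed Zimmerman–Traxler transition state with lithium bridged to the C12 alkoxide, so the non-enolisable ynal is delivered on the alkoxide face, anti to the octynyl chain (C8 = R, side chains trans), with the anti relationship at C7 (R in the diyne series) (substrate-controlled dianion aldol addition).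

**Step 6**
Reactants: 15 methyl (7R)-7-[(1R,5S)-3-chloro-5-hydroxy-5-(oct-2-yn-1-yl)-2-oxocyclopent-3-en-1-yl]-7-hydroxyhept-5-ynoate
Product: 16 methyl (5Z,7S)-7-[(1R,5S)-3-chloro-5-hydroxy-5-[(2Z)-oct-2-en-1-yl]-2-oxocyclopent-3-en-1-yl]-7-hydroxyhept-5-enoate
Conditions: H2 (1 atm), Pd/CaCO3 poisoned with Pb(OAc)2, quinoline, EtOAc, 0 °C → rt, stopped at 2 equiv H2
Reagents that add atoms: none
Why: Syn delivery of H2 on lead-poisoned palladium stops at the cis-alkene for both alkynes (Lindlar semihydrogenation) and should leave the hindered, electron-poor chloroenone, the vinylic C–Cl bond and the alcohols alone; the C7 descriptor changes from R to S only because the CIP priorities change.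

**Step 7**
Reactants: 16 methyl (5Z,7S)-7-[(1R,5S)-3-chloro-5-hydroxy-5-[(2Z)-oct-2-en-1-yl]-2-oxocyclopent-3-en-1-yl]-7-hydroxyhept-5-enoate
Product: 17 punaglandin 8, methyl (5Z,7S)-7-acetoxy-7-[(1R,5S)-3-chloro-5-hydroxy-5-[(2Z)-oct-2-en-1-yl]-2-oxocyclopent-3-en-1-yl]hept-5-enoate
Conditions: Ac2O (1.5 equiv), pyridine, CH2Cl2, −20 °C → 0 °C; cold pH 7 buffer
Reagents that add atoms: acetic anhydride, CC(=O)OC(C)=O
Why: The secondary allylic alcohol is acylated far faster than the hindered tertiary C12 alcohol (chemoselective O-acetylation), and low temperature without DMAP is intended to avoid E1cB loss of acetic acid across C7–C8; no stereocentre is touched.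

**Compound list**
1 | 1-bromooct-2-yne | CCCCCC#CCBr | starting material
2 | 5,5-dimethyl-2-(octa-1,2-dien-3-yl)-1,3,2-dioxaborinane | C=C=C(CCCCC)B1OCC(C)(C)CO1 | intermediate
3 | cyclopent-4-ene-1,3-dione | O=C1CC(=O)C=C1 | starting material
4 | 5,5-dimethyl-2-{[(1S)-1-(oct-2-yn-1-yl)-4-oxocyclopent-2-en-1-yl]oxy}-1,3,2-dioxaborinane (borate ester of 5) | CCCCCC#CC[C@@]1(OB2OCC(C)(C)CO2)C=CC(=O)C1 | intermediate
5 | (4S)-4-hydroxy-4-(oct-2-yn-1-yl)cyclopent-2-en-1-one | CCCCCC#CC[C@@]1(O)C=CC(=O)C1 | intermediate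
6 | (4S)-2-chloro-4-hydroxy-4-(oct-2-yn-1-yl)cyclopent-2-en-1-one | CCCCCC#CC[C@@]1(O)C=C(Cl)C(=O)C1 | intermediate
7 | 3,3-diethoxyprop-1-yne | CCOC(OCC)C#C | starting material
8 | 4-bromo-1,1,1-trimethoxybutane (trimethyl 4-bromoorthobutyrate) | COC(CCCBr)(OC)OC | starting material
9 | (3,3-diethoxyprop-1-yn-1-yl)lithium | [Li]C#CC(OCC)OCC | intermediate
10 | 7,7-diethoxy-1,1,1-trimethoxyhept-5-yne | CCOC(OCC)C#CCCCC(OC)(OC)OC | intermediate
11 | methyl 7,7-diethoxyhept-5-ynoate | CCOC(OCC)C#CCCCC(=O)OC | intermediate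
12 | methyl 7-oxohept-5-ynoate | COC(=O)CCCC#CC=O | intermediate
13 | dilithium (5S)-3-chloro-5-(oct-2-yn-1-yl)cyclopenta-1,3-diene-2,5-bis(olate) (alkoxide–dienolate dianion of 6) | CCCCCC#CC[C@@]1(O[Li])C=C(Cl)C(O[Li])=C1 | intermediate
14 | dilithium bis-alkoxide of 15 (C7 and C12 oxygens lithiated; 7R, 8R, 12S) | CCCCCC#CC[C@@]1(O[Li])C=C(Cl)C(=O)[C@@H]1[C@H](C#CCCCC(=O)OC)O[Li] | intermediate
15 | methyl (7R)-7-[(1R,5S)-3-chloro-5-hydroxy-5-(oct-2-yn-1-yl)-2-oxocyclopent-3-en-1-yl]-7-hydroxyhept-5-ynoate | CCCCCC#CC[C@@]1(O)C=C(Cl)C(=O)[C@@H]1[C@H](C#CCCCC(=O)OC)O | intermediate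
16 | methyl (5Z,7S)-7-[(1R,5S)-3-chloro-5-hydroxy-5-[(2Z)-oct-2-en-1-yl]-2-oxocyclopent-3-en-1-yl]-7-hydroxyhept-5-enoate | CCCCC/C=C\C[C@@]1(O)C=C(Cl)C(=O)[C@@H]1[C@H](/C=C\CCCC(=O)OC)O | intermediate
17 | punaglandin 8, methyl (5Z,7S)-7-acetoxy-7-[(1R,5S)-3-chloro-5-hydroxy-5-[(2Z)-oct-2-en-1-yl]-2-oxocyclopent-3-en-1-yl]hept-5-enoate | CCCCC/C=C\C[C@@]1(O)C=C(Cl)C(=O)[C@@H]1[C@H](/C=C\CCCC(=O)OC)OC(C)=O | target

**Step count**
Total: 7 steps. Longest linear sequence: 6 steps (steps 1, 2, 3, 5, 6, 7 from 1-bromooct-2-yne); step 4 is the side branch.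

**Three steps most likely to fail, with fallbacks**

Step 2 (the proposed new propargylboration). The ene-dione may polymerise or add twice, and the catalyst may not distinguish the CH=CH arm from the CH2C(=O) arm well enough. The fallback uses only known chemistry and gives up catalytic induction for a resolution. It sets out from 1 and comes back at 5.
- NaC5H5 in THF is alkylated with 1 at −40 °C to give 5-(oct-2-yn-1-yl)cyclopenta-1,3-diene F1.
- On warming to 0 °C this undergoes the [1,5]-hydrogen shift to 1-(oct-2-yn-1-yl)cyclopenta-1,3-diene F2.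
- Sensitised photooxygenation (O2, tetraphenylporphyrin, hν, CH2Cl2, −78 °C) gives by [4+2] addition the endoperoxide rac-1-(oct-2-yn-1-yl)-2,3-dioxabicyclo[2.2.1]hept-5-ene F3.
- Et3N at −78 °C → 0 °C effects the Kornblum–DeLaMare rearrangement (loss of the single bridgehead hydrogen) to racemic 4-hydroxy-4-(oct-2-yn-1-yl)cyclopent-2-en-1-one F4.
- Preparative chromatography on a chiral stationary phase gives 5; the unwanted (R)-4-hydroxy-4-(oct-2-yn-1-yl)cyclopent-2-en-1-one F5 is set aside.

Step 5 (dianion aldol). The risks are facial and anti/syn selectivity with a slim ynal, and retro-aldol opening of the tertiary lithium alkoxide before the second deprotonation. The fallback is the protected mono-enolate route. It sets out from 6 and comes back at 15.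
- Me3SiOTf/2,6-lutidine (CH2Cl2, −78 °C) gives the silyl ether (4S)-2-chloro-4-(oct-2-yn-1-yl)-4-(trimethylsilyloxy)cyclopent-2-en-1-one F6.
- LiN(i-Pr)2 in THF at −78 °C gives its lithium enolate F7.
- Addition of 12 gives the lithium aldolate F8, and AcOH quench at −78 °C gives the silyl-protected aldol methyl (7R)-7-[(1R,5S)-3-chloro-5-(oct-2-yn-1-yl)-2-oxo-5-(trimethylsilyloxy)cyclopent-3-en-1-yl]-7-hydroxyhept-5-ynoate F9.
- AcOH–THF–H2O at rt removes the silyl group to give 15.

Step 3 (direct α-chlorination). The risks are competing chlorination of the alkyne, pyridinium by-products, or low conversion on the free hydroxy-enone. The fallback is the epoxide route. It sets out from 5 and comes back at 6.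
- Weitz–Scheffer epoxidation (t-BuOOH, DBU, CH2Cl2, 0 °C) gives the epoxy ketone (4S)-2,3-epoxy-4-hydroxy-4-(oct-2-yn-1-yl)cyclopentan-1-one F10. The epoxide is expected cis to the hydroxyl and anti to the chain; either epimer serves.
- HCl in CHCl3 at 0 °C opens it at the α-carbon to the trans-chlorohydrin (4S)-2-chloro-3,4-dihydroxy-4-(oct-2-yn-1-yl)cyclopentan-1-one F11, which loses water in the same flask to give 6.

**Further compounds**
F1 | step 2 | 5-(oct-2-yn-1-yl)cyclopenta-1,3-diene | CCCCCC#CCC1C=CC=C1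
F2 | step 2 | 1-(oct-2-yn-1-yl)cyclopenta-1,3-diene | CCCCCC#CCC1=CC=CC1
F3 | step 2 | rac-1-(oct-2-yn-1-yl)-2,3-dioxabicyclo[2.2.1]hept-5-ene | CCCCCC#CCC12CC(OO1)C=C2
F4 | step 2 | rac-4-hydroxy-4-(oct-2-yn-1-yl)cyclopent-2-en-1-one | CCCCCC#CCC1(O)C=CC(=O)C1
F5 | step 2 | (4R)-4-hydroxy-4-(oct-2-yn-1-yl)cyclopent-2-en-1-one | CCCCCC#CC[C@]1(O)C=CC(=O)C1
F6 | step 5 | (4S)-2-chloro-4-(oct-2-yn-1-yl)-4-(trimethylsilyloxy)cyclopent-2-en-1-one | CCCCCC#CC[C@@]1(O[Si](C)(C)C)C=C(Cl)C(=O)C1
F7 | step 5 | lithium (5S)-3-chloro-5-(oct-2-yn-1-yl)-5-(trimethylsilyloxy)cyclopenta-1,3-dien-2-olate | CCCCCC#CC[C@@]1(O[Si](C)(C)C)C=C(Cl)C(O[Li])=C1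
F8 | step 5 | lithium C7-alkoxide of F9 | CCCCCC#CC[C@@]1(O[Si](C)(C)C)C=C(Cl)C(=O)[C@@H]1[C@H](C#CCCCC(=O)OC)O[Li]
F9 | step 5 | methyl (7R)-7-[(1R,5S)-3-chloro-5-(oct-2-yn-1-yl)-2-oxo-5-(trimethylsilyloxy)cyclopent-3-en-1-yl]-7-hydroxyhept-5-ynoate | CCCCCC#CC[C@@]1(O[Si](C)(C)C)C=C(Cl)C(=O)[C@@H]1[C@H](C#CCCCC(=O)OC)O
F10 | step 3 | (4S)-2,3-epoxy-4-hydroxy-4-(oct-2-yn-1-yl)cyclopentan-1-one, epoxide cis to the hydroxyl | CCCCCC#CC[C@@]1(O)[C@@H]2O[C@@H]2C(=O)C1
F11 | step 3 | (4S)-2-chloro-3,4-dihydroxy-4-(oct-2-yn-1-yl)cyclopentan-1-one, Cl trans to 3-OH, 3-OH cis to 4-OH | CCCCCC#CC[C@@]1(O)[C@H](O)[C@@H](Cl)C(=O)C1
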